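The midnight run cannot have been one step between L and E: X and L add up to the charge, so each L gave one X, and with E charged equal to L such a step would end at 100% X, yet X stood at 70.3% with L at 29.8%.

common to all: G 50 mM

|  | L | E | remark | time |
|---|---|---|---|---|
| midnight | 0.50 M | 0.50 M | run made earlier |  |
| dawn | 0.70 M | 0.50 M | run made earlier |  |
| autumn | 1.1 M | 0.50 M | run made earlier |  |
| Sunday's | 0.50 M | 0.500 M (fed, over 3.0 h) | all else is in the flask from the start; the feed brings no volume worth counting | 4.0 h |
| Friday's | 0.50 M | 0.500 M | everything together at the start | 4.0 h |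
| Thursday's | 0.50 M (fed, over 3.0 h) | 0.500 M | all else is in the flask from the start; the feed brings no volume worth counting | 4.0 h |

| run | time / h | X / % | L / % |
|---|---|---|---|
| midnight | 0.333 | 33.1 | 66.3 |
| midnight | 0.500 | 43.7 | 56.0 |
| midnight | 0.833 | 56.5 | 44.3 |
| midnight | 1.33 | 64.3 | 34.3 |
| midnight | 2.50 | 70.6 | 29.2 |
| midnight | 4.00 | 70.3 | 29.8 |
| dawn | 0.200 | 16.4 | 83.9 |
| dawn | 0.333 | 23.8 | 76.1 |
| dawn | 0.500 | 30.4 | 68.5 |
| dawn | 0.833 | 40.0 | 59.6 |
| dawn | 1.33 | 45.2 | 53.4 |
| dawn | 2.50 | 49.9 | 50.1 |
| autumn | 0.167 | 8.8 | 90.9 |
| autumn | 0.500 | 21.3 | 79.7 |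
| autumn | 0.833 | 25.7 | 74.5 |
| autumn | 1.33 | 30.0 | 70.5 |
| autumn | 2.00 | 32.2 | 68.4 |
| autumn | 2.50 | 32.0 | 68.0 |

(scatter of a reading: 0.5 percentage points)

- the numbers in the tables scatter by 0.5 percentage points (one standard deviation)
- a reading or a percentage of X counts all its forms, free or not

- the flask with the highest amount of X, in percent of the L charged ("all alike" if they lie within 1.5 percentage points) (Sunday's / Friday's / Thursday's / all alike)
- final X, as a percentage of the L charged, in Sunday's
- final X, as a percentage of the L charged, in Friday's
- final X, as a percentage of the L charged, in Thursday's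

I built the flask up from the main step. The last readings of X, taken in molar terms, were 0.351 M, 0.349 M and 0.352 M with L charged from 0.50 M to 1.1 M, so I took this step as indifferent to c(L) and first order in E, as long as L stands. The mean of these readings, 0.351 M, then asked for a second process, a first-order loss of E. Both rates follow c(E), so their comparison does not drift, and I named the share φ, the rate of E into X over the total rate of use of E at one moment (the selectivity), 70.2%. The midnight reading at 0.500 h gave a total constant of 1.95 /h, which split into 1.37 /h towards X and 0.581 /h lost.

I therefore reckoned Friday's at 70.2%. Feeding E in Sunday's leaves φ alone in this reckoning, but I estimated about 0.0122 M of E unspent at the end, which gave me 68.5%.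

Feeding L in Thursday's makes the comparison drift. The feed of 0.167 M/h is slower than the 0.684 M/h the main step could take at the start, so I let X follow the feed, with the share beginning at 36.5%. In my reckoning it climbs as c(E) falls, reaching φ at 0.122 M, after 1.13 h. Adding the X fed up to then to φ of the remaining E gave me 54.7%, so I put Friday's highest.

The forecast also named Friday's, with 68%, 70% and 41% for Sunday's, Friday's and Thursday's, near my first two but below my Thursday's, reasoning that “Feeding L starves the early reaction while E still decays”.

The flasks gave 68.3%, 70.1% and 52.9% in that order, with Friday's highest.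

    Z ⇌ X, rate k1*(cs1 - [X]) while solid is left; crystals form when [X] > cs1 (solubility = 9.40 mM, k = 0.0170 /s)
    E → Q (k = 1.60 × 10⁻⁴ /s)
    X → J (k = 1.20 × 10⁻⁶ /s)
    L + E + G → X + G, rate k4*[L]*[E]*[G]/(1 + ([L]/sat4)) (5.10 mM, k = 1.50 /M²/s)

At the end of Thursday's, the rate of E into X over the rate into Q was 2.3, but by 2.00 h the path to Q already had 96% of its turnover behind it, and Q ended at 0.235 M against 0.149 M in Friday's. For a flask like Thursday's with 0.30 M of E, the same reckoning with φ gives 37.9%, and that flask stood at 36.1%.

Readings and results were generated by integration for substances that don't exist; the scatter is artificial.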